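## Retrosynthetic overview

1. The target comes in one acid-hydrolysis step from a fully masked α-acyloxy amide (activated 2-pyridyl amide, tert-butyl ester, catechol acetonide, aryl acetate).
2. Key disconnection: the lactate C1–C2 bond, together with the ester C–O bond and the (R) centre, by a catalytic asymmetric three-component α-addition. An isocyanide carbon acts as a carboxyl-anion equivalent towards an arylacetaldehyde, and the benzodioxane cinnamic acid is the acyl donor.
3. The cinnamic acid comes from a Heck coupling of a 7-bromo-cis-benzodioxane ester with acrylic acid; the cis-(2R,3R) centres come from asymmetric hydrogenation of the tetrasubstituted 1,4-benzodioxine.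
4. The benzodioxine comes from copper-catalysed enolate O-arylation of an α-aryloxy β-keto ester, itself from a crossed Claisen condensation; the aldehyde comes from ozonolysis of eugenyl acetate.
5. Ring order: catechol acetonide (protecting ring) first, then the 1,4-dioxine ring, then its reduction to the cis-dioxane; no other ring is made.

Assumption: the SMILES is read literally, giving (R) at the lactate carbon and a cis-(2R,3R) benzodioxane (CO2H on C2 and aryl on C3 on the same face, side chain on C7 para to O4); the facial sense of the two chiral catalysts is chosen as needed for this isomer and must be confirmed on the first run.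

## Route

Step 1
Reactants: 1 methyl 3,4-dihydroxybenzoate
Product: 2 methyl 2,2-dimethyl-1,3-benzodioxole-5-carboxylate
Conditions: 2,2-dimethoxypropane (3 equiv), p-toluenesulfonic acid monohydrate (5 mol%), toluene, reflux, MeOH removed over 4 Å molecular sieves
Reagents that add atoms: 2,2-dimethoxypropane, COC(C)(C)OC
Why: Acid-catalysed transketalisation of the catechol, driven by removal of methanol, gives the catechol acetonide that survives base, copper, hydrogen and palladium and is removed in the final acid step; no stereocentre is formed.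

Step 2
Reactants: 3 2,5-dibromophenol; 4 tert-butyl bromoacetate
Product: 5 tert-butyl (2,5-dibromophenoxy)acetate
Conditions: K2CO3 (1.5 equiv), acetone, reflux
Reagents that add atoms: none
Why: Williamson ether synthesis in which the phenoxide displaces the activated primary bromide by an SN2 reaction; no stereocentre is formed.

Step 3
Reactants: 5 tert-butyl (2,5-dibromophenoxy)acetate; 2 methyl 2,2-dimethyl-1,3-benzodioxole-5-carboxylate
Product: 7 tert-butyl 2-(2,5-dibromophenoxy)-3-(2,2-dimethyl-1,3-benzodioxol-5-yl)-3-oxopropanoate (racemic), via lithium enolate 6 (not isolated)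
Conditions: LiN(SiMe3)2 (2.1 equiv), THF, −78 °C; then 2, −78 → 0 °C; AcOH quench
Reagents that add atoms: none
Why: Crossed Claisen condensation in which the preformed enolate of the hindered tert-butyl ester acylates on the non-enolisable methyl aryl ester and the second equivalent of base drives the equilibrium by deprotonating the β-keto ester, whose single labile stereocentre is erased in the next step.

Step 4
Reactants: 7 tert-butyl 2-(2,5-dibromophenoxy)-3-(2,2-dimethyl-1,3-benzodioxol-5-yl)-3-oxopropanoate
Product: 8 tert-butyl 7-bromo-3-(2,2-dimethyl-1,3-benzodioxol-5-yl)-1,4-benzodioxine-2-carboxylate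
Conditions: CuI (10 mol%), 1,10-phenanthroline (20 mol%), Cs2CO3 (1.5 equiv), toluene, 100 °C
Reagents that add atoms: none
Why: Intramolecular Ullmann-type C–O coupling under monovalent copper catalysis in which the enolate oxygen of the β-keto ester is arylated by the ortho bromide to close the six-membered 1,4-dioxine ring (C-arylation would need a four-membered ring and the bromide para to the new C–O bond can only react intermolecularly), placing the remaining bromide at C7 and removing the labile stereocentre.

Step 5
Reactants: 8 tert-butyl 7-bromo-3-(2,2-dimethyl-1,3-benzodioxol-5-yl)-1,4-benzodioxine-2-carboxylate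
Product: 9 tert-butyl (2R,3R)-7-bromo-3-(2,2-dimethyl-1,3-benzodioxol-5-yl)-2,3-dihydro-1,4-benzodioxine-2-carboxylate (cis)
Conditions: H2 (50 bar), [Ir(cod)(L)][B(3,5-(CF3)2C6H3)4] (2 mol%; cod = cycloocta-1,5-diene; L = 4-tert-butyl-2-[2-(diphenylphosphanyl)phenyl]-4,5-dihydro-1,3-oxazole, whichever enantiomer leads to the 2R,3R ester), CH2Cl2, 25 °C
Reagents that add atoms: none
Why: Proposed new method: an inner-sphere iridium dihydride adds both hydrogens to the same face of the tetrasubstituted C2=C3 enol-ether double bond (ester carbonyl as second binding point), so the cis relationship follows from syn addition and the chiral P,N ligand selects the face that gives (2R,3R) while the aryl bromide is untouched, the closest known reaction types being iridium P,N-ligand asymmetric hydrogenation of tetrasubstituted olefins and cyclic enol ethers and the iridium-catalysed asymmetric hydrogenation of 2-substituted 1,4-benzodioxines.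

Step 6
Reactants: 9 tert-butyl (2R,3R)-7-bromo-3-(2,2-dimethyl-1,3-benzodioxol-5-yl)-2,3-dihydro-1,4-benzodioxine-2-carboxylate; 10 acrylic acid
Product: 11 (E)-3-[(2R,3R)-2-(tert-butoxycarbonyl)-3-(2,2-dimethyl-1,3-benzodioxol-5-yl)-2,3-dihydro-1,4-benzodioxin-7-yl]prop-2-enoic acid
Conditions: Pd[P(t-Bu)3]2 (3 mol%), Cy2NMe (2.2 equiv), 1,4-dioxane, 50 °C; aq. citric acid work-up
Reagents that add atoms: none
Why: Mizoroki–Heck reaction in which oxidative addition of the aryl bromide to zerovalent palladium, syn insertion of acrylic acid and syn β-hydride elimination give the (E)-cinnamic acid directly, the hindered amine and low temperature leaving the epimerisable C2 centre and both acid-labile groups intact.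

Step 7
Reactants: 12 4-allyl-2-methoxyphenyl acetate (eugenyl acetate)
Product: 14 2-(4-acetoxy-3-methoxyphenyl)acetaldehyde, via secondary ozonide 13 (not isolated)
Conditions: O3, CH2Cl2, −78 °C; then PPh3 (1.1 equiv), −78 °C → rt; used at once
Reagents that add atoms: ozone, [O-][O+]=O
Why: Ozonolysis in which 1,3-dipolar cycloaddition of ozone to the terminal alkene and rearrangement give the secondary ozonide that triphenylphosphine reduces to the arylacetaldehyde, the acetylated ring being too electron-poor to compete for ozone; no stereocentre is carried forward.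

Step 8
Reactants: 11 (E)-3-[(2R,3R)-2-(tert-butoxycarbonyl)-3-(2,2-dimethyl-1,3-benzodioxol-5-yl)-2,3-dihydro-1,4-benzodioxin-7-yl]prop-2-enoic acid; 14 2-(4-acetoxy-3-methoxyphenyl)acetaldehyde; 15 2-bromo-6-isocyanopyridine
Product: 16 (2R)-3-(4-acetoxy-3-methoxyphenyl)-1-[(6-bromopyridin-2-yl)amino]-1-oxopropan-2-yl (E)-3-[(2R,3R)-2-(tert-butoxycarbonyl)-3-(2,2-dimethyl-1,3-benzodioxol-5-yl)-2,3-dihydro-1,4-benzodioxin-7-yl]prop-2-enoate
Conditions: 3,3'-bis(2,4,6-triisopropylphenyl)-1,1'-binaphthalene-2,2'-diyl hydrogen phosphate (10 mol%; enantiomer chosen to give the (R) lactate centre), 4 Å molecular sieves, CH2Cl2 (0.2 M), 0 °C → rt; 14 and 15 at 1.5 equiv each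
Reagents that add atoms: none
Why: Catalytic enantioselective Passerini three-component reaction in which the divalent isocyanide carbon, acting as a carboxyl (acyl) anion equivalent, adds to the Si face of the aldehyde held in the hydrogen-bonded pair of chiral phosphoric acid and carboxylic acid and a Mumm-type acyl shift then places the cinnamoyl group on the new carbinol oxygen, so that the lactate C1–C2 bond, the ester linkage and the (R) centre are formed in one operation.

Step 9
Reactants: 16 (2R)-3-(4-acetoxy-3-methoxyphenyl)-1-[(6-bromopyridin-2-yl)amino]-1-oxopropan-2-yl (E)-3-[(2R,3R)-2-(tert-butoxycarbonyl)-3-(2,2-dimethyl-1,3-benzodioxol-5-yl)-2,3-dihydro-1,4-benzodioxin-7-yl]prop-2-enoate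
Product: 17 target
Conditions: 3 M HCl, 1,4-dioxane/H2O (3:1), 40 °C, argon, HPLC control
Reagents that add atoms: water, O
Why: Acid-catalysed hydrolysis in which the N-(6-bromopyridin-2-yl) amide behaves as an activated amide (the protonated aminopyridine is a good leaving group) and is cleaved under the same conditions that remove the tert-butyl ester, the catechol acetonide and the aryl acetate, while the hindered conjugated secondary cinnamate ester and all three stereocentres, none of which is enolised under these conditions, are kept.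

## Compound list

1 | methyl 3,4-dihydroxybenzoate | COC(=O)c1ccc(O)c(O)c1 | starting material
2 | methyl 2,2-dimethyl-1,3-benzodioxole-5-carboxylate | COC(=O)c1ccc2OC(C)(C)Oc2c1 | intermediate
3 | 2,5-dibromophenol | Oc1cc(Br)ccc1Br | starting material
4 | tert-butyl bromoacetate | BrCC(=O)OC(C)(C)C | starting material
5 | tert-butyl (2,5-dibromophenoxy)acetate | CC(C)(C)OC(=O)COc1cc(Br)ccc1Br | intermediate
6 | lithium enolate of 5, lithium 1-tert-butoxy-2-(2,5-dibromophenoxy)ethenolate | [Li]OC(OC(C)(C)C)=COc1cc(Br)ccc1Br | intermediate (not isolated)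
7 | tert-butyl 2-(2,5-dibromophenoxy)-3-(2,2-dimethyl-1,3-benzodioxol-5-yl)-3-oxopropanoate (racemic) | CC(C)(C)OC(=O)C(Oc1cc(Br)ccc1Br)C(=O)c1ccc2OC(C)(C)Oc2c1 | intermediate
8 | tert-butyl 7-bromo-3-(2,2-dimethyl-1,3-benzodioxol-5-yl)-1,4-benzodioxine-2-carboxylate | CC(C)(C)OC(=O)C1=C(c2ccc3OC(C)(C)Oc3c2)Oc2ccc(Br)cc2O1 | intermediate
9 | tert-butyl (2R,3R)-7-bromo-3-(2,2-dimethyl-1,3-benzodioxol-5-yl)-2,3-dihydro-1,4-benzodioxine-2-carboxylate (cis) | Brc1ccc2c(c1)O[C@@H](C(=O)OC(C)(C)C)[C@@H](c1ccc3OC(C)(C)Oc3c1)O2 | intermediate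
10 | acrylic acid | C=CC(=O)O | starting material
11 | (E)-3-[(2R,3R)-2-(tert-butoxycarbonyl)-3-(2,2-dimethyl-1,3-benzodioxol-5-yl)-2,3-dihydro-1,4-benzodioxin-7-yl]prop-2-enoic acid | OC(=O)/C=C/c1ccc2c(c1)O[C@@H](C(=O)OC(C)(C)C)[C@@H](c1ccc3OC(C)(C)Oc3c1)O2 | intermediate
12 | 4-allyl-2-methoxyphenyl acetate (eugenyl acetate) | C=CCc1ccc(OC(C)=O)c(OC)c1 | starting material
13 | 3-(4-acetoxy-3-methoxybenzyl)-1,2,4-trioxolane (secondary ozonide, racemic) | COc1cc(CC2OCOO2)ccc1OC(C)=O | intermediate (not isolated)
14 | 2-(4-acetoxy-3-methoxyphenyl)acetaldehyde | COc1cc(CC=O)ccc1OC(C)=O | intermediate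
15 | 2-bromo-6-isocyanopyridine | [C-]#[N+]c1cccc(Br)n1 | starting material
16 | (2R)-3-(4-acetoxy-3-methoxyphenyl)-1-[(6-bromopyridin-2-yl)amino]-1-oxopropan-2-yl (E)-3-[(2R,3R)-2-(tert-butoxycarbonyl)-3-(2,2-dimethyl-1,3-benzodioxol-5-yl)-2,3-dihydro-1,4-benzodioxin-7-yl]prop-2-enoate | COc1cc(C[C@@H](OC(=O)/C=C/c2ccc3c(c2)O[C@@H](C(=O)OC(C)(C)C)[C@@H](c2ccc4OC(C)(C)Oc4c2)O3)C(=O)Nc2cccc(Br)n2)ccc1OC(C)=O | intermediate
17 | (2R,3R)-7-[(E)-3-{[(1R)-1-carboxy-2-(4-hydroxy-3-methoxyphenyl)ethyl]oxy}-3-oxoprop-1-en-1-yl]-3-(3,4-dihydroxyphenyl)-2,3-dihydro-1,4-benzodioxine-2-carboxylic acid | COc1cc(C[C@@H](OC(=O)/C=C/c2ccc3c(c2)O[C@@H](C(=O)O)[C@@H](c2ccc(O)c(O)c2)O3)C(=O)O)ccc1O | target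

## Step count and risks

Total step count: 9.
Longest linear sequence: 7 steps (steps 1, 3, 4, 5, 6, 8, 9; the branch through step 2 is equally long).

Steps most likely to fail:

**Step 5 (asymmetric hydrogenation of a tetrasubstituted enol-ether ester).** The risk is low conversion or poor enantioselectivity. The fallback sets out from 8 and comes back at 9. Compound 8 is hydrogenated with the achiral complex [Ir(cod)(PCy3)(C5H5N)]PF6 (5 mol%, H2 50 bar, CH2Cl2, rt). Syn addition still gives only the cis ester, now as the racemate: 9 together with its mirror image, tert-butyl (2S,3S)-7-bromo-3-(2,2-dimethyl-1,3-benzodioxol-5-yl)-2,3-dihydro-1,4-benzodioxine-2-carboxylate F1. Preparative chiral supercritical-fluid chromatography separates the two and returns 9. Stereocontrol thus moves from asymmetric catalysis to diastereoselective reduction plus resolution.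

**Step 8 (three-component coupling with a bulky, chiral acid).** The risk is slow reaction or poor catalyst control (mismatch) with acid 11. The fallback sets out from 9 (with 10, 14 and 15) and comes back at 16. The same chiral phosphoric acid-catalysed Passerini reaction is run on the small acid: 10, 14 and 15 give (2R)-3-(4-acetoxy-3-methoxyphenyl)-1-[(6-bromopyridin-2-yl)amino]-1-oxopropan-2-yl prop-2-enoate F2, whose enantiopurity can be raised by crystallisation. A Mizoroki–Heck coupling of this acrylate with bromide 9 (Pd[P(t-Bu)3]2, Cy2NMe, 1,4-dioxane, 50 °C) then gives 16. Step 6 is omitted, and the fragment union becomes the Heck reaction instead of the three-component coupling.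

**Step 9 (one-pot amide hydrolysis and global deprotection).** The risk is that the pyridyl amide needs forcing acid, which would start to cleave the cinnamate ester or epimerise the benzylic C3 centre. The fallback sets out from 16 and comes back at 17. Boc2O with catalytic 4-(dimethylamino)pyridine in MeCN at rt converts the secondary amide into its twisted imide, the N-(tert-butoxycarbonyl) derivative of 16 F3. LiOH/H2O2 in THF/H2O at 0 °C (then Na2SO3) cleaves this activated acyl–nitrogen bond selectively, and also the aryl acetate. This gives (2R)-2-{[(E)-3-[(2R,3R)-2-(tert-butoxycarbonyl)-3-(2,2-dimethyl-1,3-benzodioxol-5-yl)-2,3-dihydro-1,4-benzodioxin-7-yl]prop-2-enoyl]oxy}-3-(4-hydroxy-3-methoxyphenyl)propanoic acid F4. Brief treatment with CF3CO2H/H2O (9:1) at rt removes the tert-butyl ester and the acetonide to give 17. The amide is thus cleaved by a nucleophile at 0 °C, and acid is needed only for the two most labile groups.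

## Further compounds

F1 | step 5 | tert-butyl (2S,3S)-7-bromo-3-(2,2-dimethyl-1,3-benzodioxol-5-yl)-2,3-dihydro-1,4-benzodioxine-2-carboxylate | Brc1ccc2c(c1)O[C@H](C(=O)OC(C)(C)C)[C@H](c1ccc3OC(C)(C)Oc3c1)O2
F2 | step 8 | (2R)-3-(4-acetoxy-3-methoxyphenyl)-1-[(6-bromopyridin-2-yl)amino]-1-oxopropan-2-yl prop-2-enoate | COc1cc(C[C@@H](OC(=O)C=C)C(=O)Nc2cccc(Br)n2)ccc1OC(C)=O
F3 | step 9 | N-(tert-butoxycarbonyl) derivative of 16 | COc1cc(C[C@@H](OC(=O)/C=C/c2ccc3c(c2)O[C@@H](C(=O)OC(C)(C)C)[C@@H](c2ccc4OC(C)(C)Oc4c2)O3)C(=O)N(C(=O)OC(C)(C)C)c2cccc(Br)n2)ccc1OC(C)=O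
F4 | step 9 | (2R)-2-{[(E)-3-[(2R,3R)-2-(tert-butoxycarbonyl)-3-(2,2-dimethyl-1,3-benzodioxol-5-yl)-2,3-dihydro-1,4-benzodioxin-7-yl]prop-2-enoyl]oxy}-3-(4-hydroxy-3-methoxyphenyl)propanoic acid | COc1cc(C[C@@H](OC(=O)/C=C/c2ccc3c(c2)O[C@@H](C(=O)OC(C)(C)C)[C@@H](c2ccc4OC(C)(C)Oc4c2)O3)C(=O)O)ccc1O
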